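The route rests on cutting the bond between C3 of the isoxazolidine ring and the first CH2 of the 8-(pyridin-3-yl)octyl chain. C3 is the one ring carbon bonded to O2, so at the lactone level the N1–O2–C3(=O) unit of the cis-fused cyclopenta[c]isoxazolidine is a cyclic O-acyl hydroxylamine, a tethered acyl donor. The key step adds [8-(pyridin-3-yl)octyl]magnesium bromide to the enantiopure N-[13-(pyridin-3-yl)tridecyl] lactone, joining both pyridine-bearing halves and giving the C3 hemiketal. Hydride is then delivered to the derived oxocarbenium ion from the convex face, which places the chain on the concave face as in the target. The lactone comes from (1S,2R)-2-aminocyclopentanecarboxylic acid.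

Key step: step 7

Assumption: (1S,2R)-2-aminocyclopentane-1-carboxylic acid (the enantiomer of natural cispentacin) is taken as commercially available in enantiopure form; hemiketal 17 is drawn without configuration at C3 because both epimers converge on the same oxocarbenium ion.

Step 1
Reactants: 1 3-methylpyridine; 2 1,12-dibromododecane
Product: 4 3-(13-bromotridecyl)pyridine, via 3-picolyllithium 3 (not isolated)
Conditions: LiN(i-Pr)2, THF, −78 °C; then added to 2 (3 equiv), THF, −78 → 0 °C; short SiO2 column (removes excess 2); product kept cold in solution and used at once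
Reagents that add atoms: none
Why: Lateral lithiation of 3-picoline gives the picolyl anion, which should be alkylated once (SN2) by the dibromide held in excess under inverse addition.

Step 2
Reactants: 5 (1S,2R)-2-aminocyclopentane-1-carboxylic acid
Product: 6 methyl (1S,2R)-2-aminocyclopentane-1-carboxylate hydrochloride
Conditions: SOCl2, MeOH, 0 °C → reflux
Reagents that add atoms: methanol CO; thionyl chloride O=S(Cl)Cl
Why: Acid-mediated esterification (SOCl2/MeOH) keeps the amine protonated and leaves both stereocentres, which become C3a and C6a of the target, untouched.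

Step 3
Reactants: 6 methyl (1S,2R)-2-aminocyclopentane-1-carboxylate hydrochloride; 4 3-(13-bromotridecyl)pyridine
Product: 7 methyl (1S,2R)-2-{[13-(pyridin-3-yl)tridecyl]amino}cyclopentane-1-carboxylate
Conditions: 6 (2.5 equiv, excess recovered), K2CO3, NaI (cat.), MeCN, 60 °C
Reagents that add atoms: none
Why: SN2 N-alkylation with Finkelstein assistance should stop at the secondary amine because the α-branched primary amine is used in excess and is far more nucleophilic than the pyridine nitrogen or the hindered product.

Step 4
Reactants: 7 methyl (1S,2R)-2-{[13-(pyridin-3-yl)tridecyl]amino}cyclopentane-1-carboxylate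
Product: 8 methyl (1S,2R)-2-{(benzoyloxy)[13-(pyridin-3-yl)tridecyl]amino}cyclopentane-1-carboxylate
Conditions: (PhCO2)2, K2HPO4, DMF, rt
Reagents that add atoms: dibenzoyl peroxide O=C(OOC(=O)c1ccccc1)c1ccccc1
Why: Attack of the secondary amine on the peroxide O–O bond (buffered N-benzoyloxylation of amines with dibenzoyl peroxide) installs the N–O bond at the hydroxylamine level without over-oxidation to a nitrone and without oxidising the pyridine.

Step 5
Reactants: 8 methyl (1S,2R)-2-{(benzoyloxy)[13-(pyridin-3-yl)tridecyl]amino}cyclopentane-1-carboxylate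
Product: 10 (3aS,6aR)-1-[13-(pyridin-3-yl)tridecyl]hexahydro-3H-cyclopenta[c][1,2]oxazol-3-one, via N-hydroxy amino ester 9 (not isolated)
Conditions: K2CO3 (0.2 equiv), MeOH, 0 °C; filter, evaporate; PhMe, 90 °C (−MeOH)
Reagents that add atoms: none
Why: Methanolysis transfers the benzoyl group to methanol, and the freed N–OH, held cis to the methyl ester, should lactonise on heating (5-exo-trig acyl substitution, the known closure of β-(N-hydroxyamino) esters to isoxazolidin-5-ones), the cis ring fusion being carried over from 5.

Step 6
Reactants: 11 3-bromopyridine; 12 1,8-dibromooctane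
Product: 14 3-(8-bromooctyl)pyridine, via pyridin-3-ylmagnesium chloride 13 (not isolated)
Conditions: 11, i-PrMgCl·LiCl, THF, 0 °C → rt; then added to 12 (3 equiv), Li2CuCl4 (3 mol %), N-methylpyrrolidone, THF, 0 °C; aq NH4Cl–NH3 wash, short SiO2 column (removes copper and excess 12); product kept cold in solution and used at once
Reagents that add atoms: none
Why: Bromine–magnesium exchange gives the 3-pyridyl Grignard reagent 13, which should displace one bromide of the primary dibromide held in excess under Li2CuCl4 catalysis (Kochi-type copper-catalysed Grignard–alkyl bromide cross-coupling), the secondary 2-bromopropane released in the exchange being a far slower partner.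

Step 7
Reactants: 14 3-(8-bromooctyl)pyridine; 10 (3aS,6aR)-1-[13-(pyridin-3-yl)tridecyl]hexahydro-3H-cyclopenta[c][1,2]oxazol-3-one
Product: 17 (3aS,6aR)-3-[8-(pyridin-3-yl)octyl]-1-[13-(pyridin-3-yl)tridecyl]hexahydro-1H-cyclopenta[c][1,2]oxazol-3-ol (both C3 epimers), via Grignard reagent 15 (not isolated), via magnesium hemiketalate 16 (not isolated)
Conditions: 14, Mg (I2-activated), THF, 30 °C; then 10, THF, −78 °C; AcOH, −78 °C; crude product kept cold and taken directly into step 8
Reagents that add atoms: none
Why: Grignard reagent 15 adds to the lactone carbonyl C3 of 10, and the tetrahedral adduct 16 should persist as a five-membered cyclic magnesium hemiketalate at −78 °C until the cold acetic acid quench, so no ketone is released for a second addition; the closest known reaction type is organometallic addition to lactones to give lactols, as in C-glycoside synthesis, with i-Bu2AlH reduction of isoxazolidin-5-ones to 5-hydroxyisoxazolidines as the hydride counterpart. No ring is closed: the isoxazolidine ring of 10 is retained, and any ring-opened β-(N-hydroxyamino) ketone should reclose by 5-exo-trig hemiketalisation. The only new stereocentre is the hemiketal carbon C3, which is uncontrolled and irrelevant because both epimers give the same oxocarbenium ion in step 8, while C3a and C6a come unchanged from 5. The step needs attack at C=O and not at nitrogen, which is secured because O-acyl hydroxylamines aminate organomagnesium reagents only under copper catalysis (14 is freed of copper after step 6) and backside attack on N1 is blocked inside the bicycle; it also needs tolerance of three basic nitrogens, which an alkyl Grignard reagent has at low temperature. Carbon is put in first and hydrogen last because a carbon nucleophile or radical arriving at a C3 cation or radical would enter from the convex face and give the wrong C3 epimer, and a C3 radical next to the N–O bond would be expected to fragment.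

Step 8
Reactants: 17 (3aS,6aR)-3-[8-(pyridin-3-yl)octyl]-1-[13-(pyridin-3-yl)tridecyl]hexahydro-1H-cyclopenta[c][1,2]oxazol-3-ol
Product: 19 pyrinodemin B (3S,3aS,6aR)-3-[8-(pyridin-3-yl)octyl]-1-[13-(pyridin-3-yl)tridecyl]hexahydro-1H-cyclopenta[c][1,2]oxazole, via oxocarbenium ion 18 (not isolated)
Conditions: Et3SiH, BF3·OEt2 (excess), CH2Cl2–MeCN, −40 → 0 °C
Reagents that add atoms: none
Why: BF3·OEt2 ionises the hemiketal to the bicyclic oxocarbenium ion 18 and Et3SiH should deliver hydride to its convex face, anti to the cyclopentane ring and syn to H-3a, so that H-3 ends cis to H-3a and H-6a and C3 is S (Kishi-type ionic hydrogenation of a lactol).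

Compound list
1 | 3-methylpyridine (3-picoline) | Cc1cccnc1 | starting material
2 | 1,12-dibromododecane | BrCCCCCCCCCCCCBr | starting material
3 | (pyridin-3-ylmethyl)lithium (3-picolyllithium) | [Li]Cc1cccnc1 | intermediate
4 | 3-(13-bromotridecyl)pyridine | BrCCCCCCCCCCCCCc1cccnc1 | intermediate
5 | (1S,2R)-2-aminocyclopentane-1-carboxylic acid (cis) | OC(=O)[C@H]1CCC[C@H]1N | starting material
6 | methyl (1S,2R)-2-aminocyclopentane-1-carboxylate hydrochloride | COC(=O)[C@H]1CCC[C@H]1N.Cl | intermediate
7 | methyl (1S,2R)-2-{[13-(pyridin-3-yl)tridecyl]amino}cyclopentane-1-carboxylate | COC(=O)[C@H]1CCC[C@H]1NCCCCCCCCCCCCCc1cccnc1 | intermediate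
8 | methyl (1S,2R)-2-{(benzoyloxy)[13-(pyridin-3-yl)tridecyl]amino}cyclopentane-1-carboxylate | COC(=O)[C@H]1CCC[C@H]1N(OC(=O)c1ccccc1)CCCCCCCCCCCCCc1cccnc1 | intermediate
9 | methyl (1S,2R)-2-{hydroxy[13-(pyridin-3-yl)tridecyl]amino}cyclopentane-1-carboxylate | COC(=O)[C@H]1CCC[C@H]1N(O)CCCCCCCCCCCCCc1cccnc1 | intermediate
10 | (3aS,6aR)-1-[13-(pyridin-3-yl)tridecyl]hexahydro-3H-cyclopenta[c][1,2]oxazol-3-one (cis-fused bicyclic isoxazolidin-5-one) | c1cncc(CCCCCCCCCCCCCN2OC(=O)[C@H]3CCC[C@H]32)c1 | intermediate
11 | 3-bromopyridine | Brc1cccnc1 | starting material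
12 | 1,8-dibromooctane | BrCCCCCCCCBr | starting material
13 | pyridin-3-ylmagnesium chloride | Cl[Mg]c1cccnc1 | intermediate
14 | 3-(8-bromooctyl)pyridine | BrCCCCCCCCc1cccnc1 | intermediate
15 | [8-(pyridin-3-yl)octyl]magnesium bromide | Br[Mg]CCCCCCCCc1cccnc1 | intermediate
16 | bromomagnesium (3aS,6aR)-3-[8-(pyridin-3-yl)octyl]-1-[13-(pyridin-3-yl)tridecyl]hexahydro-1H-cyclopenta[c][1,2]oxazol-3-olate (C3 epimers) | c1cncc(CCCCCCCCCCCCCN2OC(O[Mg]Br)(CCCCCCCCc3cccnc3)[C@H]3CCC[C@H]32)c1 | intermediate
17 | (3aS,6aR)-3-[8-(pyridin-3-yl)octyl]-1-[13-(pyridin-3-yl)tridecyl]hexahydro-1H-cyclopenta[c][1,2]oxazol-3-ol (C3 epimers) | c1cncc(CCCCCCCCCCCCCN2OC(O)(CCCCCCCCc3cccnc3)[C@H]3CCC[C@H]32)c1 | intermediate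
18 | (3aS,6aR)-3-[8-(pyridin-3-yl)octyl]-1-[13-(pyridin-3-yl)tridecyl]-3a,4,5,6,6a-pentahydro-1H-cyclopenta[c][1,2]oxazol-2-ium (oxocarbenium ion, O2=C3) | c1cncc(CCCCCCCCCCCCCN2[O+]=C(CCCCCCCCc3cccnc3)[C@H]3CCC[C@H]32)c1 | intermediate
19 | pyrinodemin B, (3S,3aS,6aR)-3-[8-(pyridin-3-yl)octyl]-1-[13-(pyridin-3-yl)tridecyl]hexahydro-1H-cyclopenta[c][1,2]oxazole | c1cncc(CCCCCCCCCCCCCN2O[C@@H](CCCCCCCCc3cccnc3)[C@H]3CCC[C@H]32)c1 | target

Total step count: 8. Longest linear sequence: 6 steps (5 → 6 → 7 → 8 → 10 → 17 → 19, steps 2, 3, 4, 5, 7 and 8).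

Steps most likely to fail

Step 7 (key step). The Grignard reagent may not form cleanly, because a bromide that carries a nucleophilic pyridine can self-quaternise or undergo Wurtz coupling. The tetrahedral adduct may also collapse early and take up a second equivalent. The fallback sets out from 10 and comes back at 19 with an sp-carbon nucleophile that is made by deprotonation. 3-Bromopyridine 11 and an excess of commercial octa-1,7-diyne are joined by Sonogashira coupling (PdCl2(PPh3)2, CuI, Et3N) to give 3-(octa-1,7-diyn-1-yl)pyridine F1, which is freed of copper before use. Its lithium acetylide (n-BuLi, THF, −78 °C) should add once to 10 to give (3aS,6aR)-3-[8-(pyridin-3-yl)octa-1,7-diyn-1-yl]-1-[13-(pyridin-3-yl)tridecyl]hexahydro-1H-cyclopenta[c][1,2]oxazol-3-ol F2. Et3SiH/BF3·OEt2 should reduce this from the convex face to (3R,3aS,6aR)-3-[8-(pyridin-3-yl)octa-1,7-diyn-1-yl]-1-[13-(pyridin-3-yl)tridecyl]hexahydro-1H-cyclopenta[c][1,2]oxazole F3. F3 has the same spatial arrangement as the target; the descriptor changes only because the alkynyl carbon outranks C3a. Excess diimide (TsNHNH2, NaOAc, aqueous DME, reflux) should then saturate both triple bonds without touching the N–O bond or the pyridines and give 19.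

Step 8. Ionisation under Lewis acid may be accompanied by ring opening and retro-Michael loss of the hydroxylamine, which would erode the ring-fusion stereocentres, or hydride delivery may lose facial control. The fallback sets out from 17 and comes back at 19 without a hydride addition to a cation. Dehydration (MsCl, Et3N, CH2Cl2, 0 °C) should give the exocyclic enol ether (3aS,6aR)-3-[8-(pyridin-3-yl)octylidene]-1-[13-(pyridin-3-yl)tridecyl]hexahydro-1H-cyclopenta[c][1,2]oxazole F4. Elimination toward the ring-fusion carbon is disfavoured by strain. Syn-hydrogenation (H2 1 atm, Pd/C, EtOAc) should add from the convex face and give 19; the pyridine rings of the substrate moderate the catalyst, which should hold back N–O hydrogenolysis.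

Step 5. Ring closure may stall, because a methyl ester is a poor acyl donor and the product is itself an activated ester, so the thermal transesterification equilibrium may not go to completion. The fallback sets out from 8 and comes back at 10 by making closure irreversible. LiOH (THF–H2O, 0 °C) should cleave both the benzoate and the methyl ester to give (1S,2R)-2-{hydroxy[13-(pyridin-3-yl)tridecyl]amino}cyclopentane-1-carboxylic acid F5. Carbodiimide activation (EDC·HCl, CH2Cl2, rt) should then close the N–O–C(=O) lactone to 10.

Further compounds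
F1 | step 7 | 3-(octa-1,7-diyn-1-yl)pyridine | C#CCCCCC#Cc1cccnc1
F2 | step 7 | (3aS,6aR)-3-[8-(pyridin-3-yl)octa-1,7-diyn-1-yl]-1-[13-(pyridin-3-yl)tridecyl]hexahydro-1H-cyclopenta[c][1,2]oxazol-3-ol (C3 epimers) | c1cncc(CCCCCCCCCCCCCN2OC(O)(C#CCCCCC#Cc3cccnc3)[C@H]3CCC[C@H]32)c1
F3 | step 7 | (3R,3aS,6aR)-3-[8-(pyridin-3-yl)octa-1,7-diyn-1-yl]-1-[13-(pyridin-3-yl)tridecyl]hexahydro-1H-cyclopenta[c][1,2]oxazole | c1cncc(CCCCCCCCCCCCCN2O[C@@H](C#CCCCCC#Cc3cccnc3)[C@H]3CCC[C@H]32)c1
F4 | step 8 | (3aS,6aR)-3-[8-(pyridin-3-yl)octylidene]-1-[13-(pyridin-3-yl)tridecyl]hexahydro-1H-cyclopenta[c][1,2]oxazole (E/Z mixture) | c1cncc(CCCCCCCCCCCCCN2OC(=CCCCCCCCc3cccnc3)[C@H]3CCC[C@H]32)c1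
F5 | step 5 | (1S,2R)-2-{hydroxy[13-(pyridin-3-yl)tridecyl]amino}cyclopentane-1-carboxylic acid | OC(=O)[C@H]1CCC[C@H]1N(O)CCCCCCCCCCCCCc1cccnc1
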